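The data were generated by integration for substances that don't exist; the scatter is artificial.

Through a dose, the electrophile standing in the flask plus what has reacted equals the part fed. In midnight at 30.0 min, 50.0% has been fed, and electrophile and target read 50.5% together, so the readings show no other large sink so far.

| flask | electrophile | nucleophile | free base | protic impurity | remark | time |
|---|---|---|---|---|---|---|
| midnight | 0.059 M (fed, over 1.0 h) | 1.2 equiv | 1.2 equiv | 1.18 mM | run made earlier; the fed solution adds 0.50 times the starting volume |  |
| winter | 0.059 M (fed, over 1.0 h) | 1.2 equiv | 1.3 equiv | 1.18 mM | run made earlier; the fed solution adds 0.50 times the starting volume |  |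
| north | 0.059 M (fed, over 1.0 h) | 1.20 equiv | 1.50 equiv | 1.18 mM | the fed solution adds 0.50 times the starting volume | 1.0 h |
| east | 0.059 M (fed, over 1.0 h) | 1.20 equiv | 2.00 equiv | 1.18 mM | the fed solution adds 0.50 times the starting volume | 1.0 h |

| run | time / min | electrophile / % | target / % |
|---|---|---|---|
| midnight | 2.50 | 5.9 | 1.8 |
| midnight | 8.00 | 7.3 | 6.0 |
| midnight | 15.0 | 11.1 | 15.2 |
| midnight | 20.0 | 10.2 | 23.6 |
| midnight | 30.0 | 14.1 | 36.4 |
| winter | 2.50 | 3.0 | 1.4 |
| winter | 5.00 | 5.9 | 3.9 |
| winter | 8.00 | 7.5 | 7.0 |
| winter | 15.0 | 8.9 | 16.5 |
| winter | 30.0 | 15.1 | 35.6 |

(readings scatter by 1 percentage point)

- charges are per starting volume, the dose included; the dosed solution carries all of it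
- percentages count the whole charge, also what has not yet gone in

- part of the electrophile that has reacted at the end, north
- part of the electrophile that has reacted at the end, east
- what raising the equivalents of free base from its lowest to its highest value here does to the part of the electrophile that has reacted (changes below 5 percentage points count as none) (it rises / it falls / no change)

Two chemists read this balance differently. Both start from the same step. Over the 15.0 min to 30.0 min stretch of midnight and winter, target gain is divided by standing electrophile and free nucleophile, with the volume growth allowed for. That gives a constant in fractions of the charge of 0.138 /min.

The first chemist turns it into a time at the charged nucleophile, 6.04 min. This is shorter than the dose, so she expects electrophile to be consumed nearly as it arrives, with about 89.9% reacted at the end.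

The second objects that the dose itself eats the nucleophile. He counts one nucleophile gone for each electrophile reacted, so at the end of the dose he takes free nucleophile to be the standing electrophile plus the excess over the limiting reagent, the electrophile, which is 0.200 of the charge. His time is therefore the final volume ratio over the constant times that excess, 54.4 min, the excess clock.

Two rules follow from the clock. At the end of the dose, the standing fraction times itself plus the excess equals the excess times the clock over the dosing time, times the share of the feed that reacts. The readings put that share at 81.6%, since electrophile is still climbing. After the dose, the logarithm of one plus the excess over the standing fraction grows by one per clock.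

I side with him. The first rule leaves 29.7% standing, so 70.3% has reacted. Free base stands nowhere in the clock, and midnight and winter differ in target at 30.0 min by 0.8 percentage points, within scatter, so I give north and east the same figure.

The forecast, on his side but above my figure, says 74% for north, 74% for east and no change: “I therefore treat base as a scavenger only”.

The simulation gives 70.7% for north and 71.4% for east, a change of 0.72 points, so no change.

    protic impurity + free base → quenched reagent (k = 20.0 /M/min)
    electrophile + target → side product (k = 0.230 /M/min)
    electrophile + nucleophile → acid set free + target (k = 3.00 /M/min)
    nucleophile + acid set free ⇌ protonated nucleophile, settled at all times (K = 190 /M)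
    acid set free + free base ⇌ salt of the base, settled at all times (K = 32.0 /M)

In north the quenching of protic impurity had its turnover midpoint at 0.394 min, and the main path ran with the dose, midpoint 0.475 h. The side path came later, midpoint 0.770 h, with 7.57% of the electrophile in side product at 1.00 h. North's standing electrophile is 29% against the reckoned 29.7%. North's free nucleophile at 1.00 h is 20.8% of its own charge, less than his count, with protonated nucleophile beside it at 0.0111 M. The first chemist's picture belongs to the long wait: from 29%, the clock gives 0.445% at 4.0 h, and north read then holds 0.60%, with 99.4% reacted.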